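The C5 prenyl group and the free 4-OH of ring A are traced back together, by an aromatic Claisen rearrangement, to a 4-O-(1,1-dimethylallyl) ether, which is also the only protection O4 ever needs.
Key disconnection: C2 of the furan ring / C1' of ring B. Both carbons are innately nucleophilic, so ring B enters with reversed polarity, dearomatised as 2-methoxy-p-benzoquinone 4-dimethyl ketal. It is joined to the C2 carbanion of the 3-formylbenzofuran and rearomatised reductively in the same flask.
Enabling feature: the 4'-OH stands para and the 2'-OMe ortho to C1', so C1' maps onto the only carbonyl carbon of that quinone monoketal. On the other side, C2–H lies between O1 and the C3 formyl group, which as a transient α-amino alkoxide steers lithiation to C2.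
The 3-formylbenzofuran comes from ethyl 4-hydroxy-6-methoxybenzofuran-3-carboxylate, made from mirror-symmetric 2,6-dihydroxy-4-methoxybenzaldehyde and ethyl diazoacetate, so O4 and O6 are told apart without protecting groups.
Ring order: ring A is bought and the furan ring is closed in step 2. Ring B is bought as an arene, dearomatised in step 7 and rearomatised in step 8; no further ring is formed.

Key step: step 8

Remark: the target SMILES holds no stereocentre and no stereogenic C=C (the prenyl alkene carries two methyl groups). The C2–C1' axis, flanked only by 2'-OMe, H-6', O1 and the 3-CHO on a five-membered ring, should rotate freely. The target is therefore treated as one achiral compound and no enantioselective step is planned.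

Step 1
Reactants: 1 2,4,6-trihydroxybenzaldehyde
Product: 2 2,6-dihydroxy-4-methoxybenzaldehyde
Conditions: Me2SO4 (1.0 equiv), K2CO3 (1.0 equiv), acetone, rt → 40 °C
Reagents that add atoms: dimethyl sulfate COS(=O)(=O)OC
Why: Williamson-type O-methylation should take place at the 4-OH only, because it is the most acidic hydroxyl (para to CHO) while the two ortho hydroxyls are tied up in hydrogen bonds to the carbonyl oxygen, and the product keeps the mirror symmetry that makes the next ring closure unambiguous.

Step 2
Reactants: 2 2,6-dihydroxy-4-methoxybenzaldehyde; 3 ethyl diazoacetate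
Product: 5 ethyl 4-hydroxy-6-methoxy-1-benzofuran-3-carboxylate, via hemiacetal 4 (not isolated)
Conditions: HBF4·OEt2 (10 mol %), CH2Cl2, rt; then conc. H2SO4, rt
Reagents that add atoms: none
Why: Acid-catalysed addition of the diazo ester to the aldehyde, 1,2-shift of the electron-rich aryl group with loss of N2, hemiacetal closure of the resulting 3-hydroxy-2-arylacrylate onto either of the two equivalent ortho hydroxyls and dehydration make up the known salicylaldehyde–diazoacetate annulation to benzofuran-3-carboxylates, which leaves C2–H free and the remaining OH at C4.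

Step 3
Reactants: 6 2-methylbut-3-en-2-ol
Product: 8 tert-butyl 2-methylbut-3-en-2-yl carbonate, via lithium alkoxide 7 (not isolated)
Conditions: n-BuLi, THF, 0 °C; Boc2O, 0 °C → rt; H2O quench
Reagents that add atoms: di-tert-butyl dicarbonate CC(C)(C)OC(=O)OC(=O)OC(C)(C)C
Why: Acylation of a tertiary lithium alkoxide by Boc2O is the standard preparation of mixed allyl tert-butyl carbonates.

Step 4
Reactants: 5 ethyl 4-hydroxy-6-methoxy-1-benzofuran-3-carboxylate; 8 tert-butyl 2-methylbut-3-en-2-yl carbonate
Product: 9 ethyl 6-methoxy-4-[(2-methylbut-3-en-2-yl)oxy]-1-benzofuran-3-carboxylate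
Conditions: Pd(PPh3)4 (5 mol %), THF, 0 °C, short reaction time
Reagents that add atoms: none
Why: In this Tsuji–Trost O-allylation, ionisation of 8 gives a 1,1-dimethyl-π-allylpalladium complex plus tert-butoxide, which deprotonates the 4-OH, and under kinetic control at low temperature the phenoxide should attack the more substituted allyl terminus to give the tertiary (reverse-prenyl) ether.

Step 5
Reactants: 9 ethyl 6-methoxy-4-[(2-methylbut-3-en-2-yl)oxy]-1-benzofuran-3-carboxylate
Product: 10 {6-methoxy-4-[(2-methylbut-3-en-2-yl)oxy]-1-benzofuran-3-yl}methanol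
Conditions: LiAlH4, THF, 0 °C; aq NaOH work-up
Reagents that add atoms: none
Why: Hydride reduction of the ester with LiAlH4 under non-acidic conditions and basic work-up should spare the tertiary allyl aryl ether and the acid-sensitive furylmethanol.

Step 6
Reactants: 10 {6-methoxy-4-[(2-methylbut-3-en-2-yl)oxy]-1-benzofuran-3-yl}methanol
Product: 11 6-methoxy-4-[(2-methylbut-3-en-2-yl)oxy]-1-benzofuran-3-carbaldehyde
Conditions: activated MnO2, CH2Cl2, rt
Reagents that add atoms: none
Why: Activated MnO2 oxidises heterobenzylic alcohols selectively to aldehydes under neutral conditions and should leave the vinyl group and the aryl ethers untouched.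

Step 7
Reactants: 12 2,4-dimethoxyphenol
Product: 13 2,4,4-trimethoxycyclohexa-2,5-dien-1-one
Conditions: PhI(OAc)2, MeOH, 0 °C
Reagents that add atoms: methanol CO
Why: Hypervalent-iodine oxidative dearomatisation of a 4-methoxyphenol in methanol traps the phenoxenium ion at the para carbon that already bears OMe and should give the stable p-quinone monoketal, which turns the future C1' from a nucleophilic into an electrophilic carbon.

Step 8
Reactants: 11 6-methoxy-4-[(2-methylbut-3-en-2-yl)oxy]-1-benzofuran-3-carbaldehyde; 13 2,4,4-trimethoxycyclohexa-2,5-dien-1-one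
Product: 18 2-(4-hydroxy-2-methoxyphenyl)-6-methoxy-4-[(2-methylbut-3-en-2-yl)oxy]-1-benzofuran-3-carbaldehyde, via amino alkoxide 14 (not isolated), via C2-lithio species 15 (not isolated), via quinol ketal adduct 16 (not isolated), via p-quinol 17 (not isolated)
Conditions: MeN(Li)CH2CH2NMe2 (from the amine + n-BuLi), THF, −78 °C; n-BuLi, −78 → −30 °C; 13, −78 °C; then AcOH–H2O, 0 °C → rt; Zn dust, rt
Reagents that add atoms: water O
Why: The lithium amide adds to the C3 aldehyde to give amino alkoxide 14, which masks the CHO and, together with O1, guides n-BuLi to C2–H (15); this hard carbanion adds 1,2 to the only carbonyl of quinone monoketal 13 (16), aqueous acetic acid then returns the aldehyde and hydrolyses the ketal (17), and zinc removes the doubly allylic tertiary OH by a vinylogous α-hydroxy-ketone reduction, so that ring B rearomatises as the free 4'-phenol. The closest known reaction types are the addition of aryllithiums to p-quinone monoketals followed by reductive aromatisation of the p-quinol to a 4-arylphenol, and the α-amino-alkoxide-directed lithiation of 3-formyl five-membered heteroarenes at C2. No ring is closed, ring B only returns from the cyclohexadienone level to the arene level. The stereocentres at the carbinolamine carbon and at the quinol carbon arise without control and are both erased in the same flask, so that an achiral product results. Site selectivity is needed on both partners: on ring B it is secured because the future C1' is the sole C=O of 13, with the 2'-OMe already next to it and the future 4'-oxygen position stored as the ketal, and on the benzofuran because C2–H is the most acidic C–H and the one nearest to the directing group, ahead of C5–H and C7–H. 1,2- rather than 1,4-addition follows from the hard organolithium at −78 °C, and the weakly acidic reduction at room temperature should spare the tertiary allyl ether, the vinyl group and the electron-rich aldehyde.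

Step 9
Reactants: 18 2-(4-hydroxy-2-methoxyphenyl)-6-methoxy-4-[(2-methylbut-3-en-2-yl)oxy]-1-benzofuran-3-carbaldehyde
Product: 20 Ebenfuran IV, via ortho-dienone 19 (not isolated)
Conditions: DMF, 120 °C
Reagents that add atoms: none
Why: In this aromatic Claisen rearrangement the [3,3] shift of the 1,1-dimethylallyl ether can end productively only at C5, since the other ortho position C3a is the ring fusion, it inverts the allyl unit to the linear prenyl group, and tautomerisation of dienone 19 frees the 4-OH, which is then held by a hydrogen bond to the 3-CHO.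

Compound list
1 | 2,4,6-trihydroxybenzaldehyde | O=Cc1c(O)cc(O)cc1O | starting material
2 | 2,6-dihydroxy-4-methoxybenzaldehyde | O=Cc1c(O)cc(OC)cc1O | intermediate
3 | ethyl diazoacetate | CCOC(=O)C=[N+]=[N-] | starting material
4 | ethyl 2,4-dihydroxy-6-methoxy-2,3-dihydro-1-benzofuran-3-carboxylate (racemic diastereomer mixture, not isolated) | CCOC(=O)C1C(O)Oc2cc(OC)cc(O)c12 | intermediate
5 | ethyl 4-hydroxy-6-methoxy-1-benzofuran-3-carboxylate | CCOC(=O)c1coc2cc(OC)cc(O)c12 | intermediate
6 | 2-methylbut-3-en-2-ol | C=CC(C)(C)O | starting material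
7 | lithium 2-methylbut-3-en-2-olate (not isolated) | [Li+].[O-]C(C)(C)C=C | intermediate
8 | tert-butyl 2-methylbut-3-en-2-yl carbonate | C=CC(C)(C)OC(=O)OC(C)(C)C | intermediate
9 | ethyl 6-methoxy-4-[(2-methylbut-3-en-2-yl)oxy]-1-benzofuran-3-carboxylate | CCOC(=O)c1coc2cc(OC)cc(OC(C)(C)C=C)c12 | intermediate
10 | {6-methoxy-4-[(2-methylbut-3-en-2-yl)oxy]-1-benzofuran-3-yl}methanol | OCc1coc2cc(OC)cc(OC(C)(C)C=C)c12 | intermediate
11 | 6-methoxy-4-[(2-methylbut-3-en-2-yl)oxy]-1-benzofuran-3-carbaldehyde | O=Cc1coc2cc(OC)cc(OC(C)(C)C=C)c12 | intermediate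
12 | 2,4-dimethoxyphenol | COc1ccc(O)c(OC)c1 | starting material
13 | 2,4,4-trimethoxycyclohexa-2,5-dien-1-one (2-methoxy-p-benzoquinone 4-dimethyl ketal) | O=C1C=CC(OC)(OC)C=C1OC | intermediate
14 | lithium {[2-(dimethylamino)ethyl](methyl)amino}{6-methoxy-4-[(2-methylbut-3-en-2-yl)oxy]-1-benzofuran-3-yl}methanolate (racemic, not isolated) | [Li+].[O-]C(N(C)CCN(C)C)c1coc2cc(OC)cc(OC(C)(C)C=C)c12 | intermediate
15 | C2-lithiated amino alkoxide derived from 14 (racemic, not isolated) | [Li+].[Li]c1oc2cc(OC)cc(OC(C)(C)C=C)c2c1C([O-])N(C)CCN(C)C | intermediate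
16 | dilithium salt of the 1,2-adduct: 1-(benzofuran-2-yl)-2,4,4-trimethoxycyclohexa-2,5-dien-1-olate still carrying the C3 amino alkoxide (diastereomer mixture, not isolated) | [Li+].[Li+].[O-]C(N(C)CCN(C)C)c1c(oc2cc(OC)cc(OC(C)(C)C=C)c12)C1([O-])C=CC(OC)(OC)C=C1OC | intermediate
17 | 2-(1-hydroxy-2-methoxy-4-oxocyclohexa-2,5-dien-1-yl)-6-methoxy-4-[(2-methylbut-3-en-2-yl)oxy]-1-benzofuran-3-carbaldehyde (racemic, not isolated) | O=Cc1c(oc2cc(OC)cc(OC(C)(C)C=C)c12)C1(O)C=CC(=O)C=C1OC | intermediate
18 | 2-(4-hydroxy-2-methoxyphenyl)-6-methoxy-4-[(2-methylbut-3-en-2-yl)oxy]-1-benzofuran-3-carbaldehyde | O=Cc1c(oc2cc(OC)cc(OC(C)(C)C=C)c12)-c1ccc(O)cc1OC | intermediate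
19 | 2-(4-hydroxy-2-methoxyphenyl)-6-methoxy-5-(3-methylbut-2-en-1-yl)-4-oxo-4,5-dihydro-1-benzofuran-3-carbaldehyde (racemic, not isolated) | O=Cc1c(-c2ccc(O)cc2OC)oc2C=C(OC)C(CC=C(C)C)C(=O)c12 | intermediate
20 | Ebenfuran IV, 4-hydroxy-2-(4-hydroxy-2-methoxyphenyl)-6-methoxy-5-(3-methylbut-2-en-1-yl)-1-benzofuran-3-carbaldehyde (achiral) | COc1cc(O)ccc1-c1oc2cc(OC)c(CC=C(C)C)c(O)c2c1C=O | target

Total step count: 9
Longest linear sequence: 7 steps (1, 2, 4, 5, 6, 8, 9); steps 3 and 7 are side branches.

Steps most likely to fail

**Step 8.**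
- What may go wrong:
  - Electron transfer from the crowded, doubly charged aryllithium to the dienone may compete with 1,2-addition.
  - Addition next to the 2-OMe group may be slow.
  - During hydrolysis, acid may ionise the tertiary allyl ether or trigger an aryl shift of the quinol (dienone–phenol rearrangement).
  - The released diamine may intercept the freed aldehyde during the zinc reduction.
- Fallback: a matched-polarity cross-coupling replaces the carbonyl addition; it sets out from 11 and comes back at 20. Compound 11 is first heated (DMF, 120 °C), so that the Pd-labile tertiary allyl ether rearranges to 4-hydroxy-6-methoxy-5-(3-methylbut-2-en-1-yl)-1-benzofuran-3-carbaldehyde F1. Silylation (TBSOTf, 2,6-lutidine, CH2Cl2) should give 4-[(tert-butyldimethylsilyl)oxy]-6-methoxy-5-(3-methylbut-2-en-1-yl)-1-benzofuran-3-carbaldehyde F2. Zincation at C2 with (TMP)2Zn·2MgCl2·2LiCl (THF, 25 °C), a base that tolerates aldehydes, should give bis{4-[(tert-butyldimethylsilyl)oxy]-3-formyl-6-methoxy-5-(3-methylbut-2-en-1-yl)-1-benzofuran-2-yl}zinc F3. This enters a Negishi coupling (Pd(OAc)2, SPhos, THF, 50 °C) with (4-bromo-3-methoxyphenoxy)(tert-butyl)dimethylsilane F4, made from commercial 4-bromo-3-methoxyphenol (TBSCl, imidazole, DMF). The resulting 4-[(tert-butyldimethylsilyl)oxy]-2-{4-[(tert-butyldimethylsilyl)oxy]-2-methoxyphenyl}-6-methoxy-5-(3-methylbut-2-en-1-yl)-1-benzofuran-3-carbaldehyde F5 is desilylated (TBAF, AcOH, THF) to 20.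

**Step 4.**
- What may go wrong:
  - The hindered, hydrogen-bonded phenoxide may attack the unsubstituted allyl terminus.
  - Pd may re-ionise the product, with drift from the branched to the linear ether; that ether would later deliver the wrong (reverse) prenyl group at C5.
  - The chelated OH may simply not react.
- Fallback: the tertiary carbon is attached as a propargyl unit without a π-allyl intermediate; it sets out from 5 and comes back at 9. Copper-catalysed O-alkylation with commercial 3-chloro-3-methylbut-1-yne (CuCl2 cat., DBU, MeCN, 0 °C) should give ethyl 6-methoxy-4-[(2-methylbut-3-yn-2-yl)oxy]-1-benzofuran-3-carboxylate F6. Semihydrogenation over Lindlar catalyst (H2, quinoline, EtOAc) should then give 9.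

**Step 2.**
- What may go wrong:
  - Addition of the diazo ester to the strongly deactivated, doubly hydrogen-bonded aldehyde may be sluggish.
  - O–H insertion into the phenols and oligomerisation of the diazo ester may compete.
- Fallback: the 1,2-aryl shift is carried out oxidatively on a cinnamate instead of through a diazonium betaine; it sets out from 2 and comes back at 5. Protection (MOMCl, i-Pr2NEt, CH2Cl2) should give 4-methoxy-2,6-bis(methoxymethoxy)benzaldehyde F7. A Wittig reaction (Ph3P=CHCO2Et, toluene, reflux) should give ethyl (E)-3-[4-methoxy-2,6-bis(methoxymethoxy)phenyl]prop-2-enoate F8. Iodine(III)-mediated oxidative rearrangement (PhI(OH)OTs, HC(OMe)3, MeOH) should give racemic ethyl 3,3-dimethoxy-2-[4-methoxy-2,6-bis(methoxymethoxy)phenyl]propanoate F9. Acid (p-TsOH, aq EtOH, reflux) removes both MOM groups and closes and aromatises the furan ring to 5.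

Further compounds
F1 | step 8 | 4-hydroxy-6-methoxy-5-(3-methylbut-2-en-1-yl)-1-benzofuran-3-carbaldehyde | O=Cc1coc2cc(OC)c(CC=C(C)C)c(O)c12
F2 | step 8 | 4-[(tert-butyldimethylsilyl)oxy]-6-methoxy-5-(3-methylbut-2-en-1-yl)-1-benzofuran-3-carbaldehyde | O=Cc1coc2cc(OC)c(CC=C(C)C)c(O[Si](C)(C)C(C)(C)C)c12
F3 | step 8 | bis{4-[(tert-butyldimethylsilyl)oxy]-3-formyl-6-methoxy-5-(3-methylbut-2-en-1-yl)-1-benzofuran-2-yl}zinc | O=Cc1c([Zn]c2oc3cc(OC)c(CC=C(C)C)c(O[Si](C)(C)C(C)(C)C)c3c2C=O)oc2cc(OC)c(CC=C(C)C)c(O[Si](C)(C)C(C)(C)C)c12
F4 | step 8 | (4-bromo-3-methoxyphenoxy)(tert-butyl)dimethylsilane | COc1cc(O[Si](C)(C)C(C)(C)C)ccc1Br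
F5 | step 8 | 4-[(tert-butyldimethylsilyl)oxy]-2-{4-[(tert-butyldimethylsilyl)oxy]-2-methoxyphenyl}-6-methoxy-5-(3-methylbut-2-en-1-yl)-1-benzofuran-3-carbaldehyde | COc1cc(O[Si](C)(C)C(C)(C)C)ccc1-c1oc2cc(OC)c(CC=C(C)C)c(O[Si](C)(C)C(C)(C)C)c2c1C=O
F6 | step 4 | ethyl 6-methoxy-4-[(2-methylbut-3-yn-2-yl)oxy]-1-benzofuran-3-carboxylate | CCOC(=O)c1coc2cc(OC)cc(OC(C)(C)C#C)c12
F7 | step 2 | 4-methoxy-2,6-bis(methoxymethoxy)benzaldehyde | O=Cc1c(OCOC)cc(OC)cc1OCOC
F8 | step 2 | ethyl (E)-3-[4-methoxy-2,6-bis(methoxymethoxy)phenyl]prop-2-enoate | CCOC(=O)/C=C/c1c(OCOC)cc(OC)cc1OCOC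
F9 | step 2 | ethyl 3,3-dimethoxy-2-[4-methoxy-2,6-bis(methoxymethoxy)phenyl]propanoate (racemic) | CCOC(=O)C(C(OC)OC)c1c(OCOC)cc(OC)cc1OCOC
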